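**Conventions.** SEM = [2-(trimethylsilyl)ethoxy]methyl. Compounds 10, 12, 13, 14, 16 and 17 are racemic. The target is 19.

## The problem

Compound 19, 5-(6-bromo-4-methoxy-1H-indol-3-yl)-4-iodo-2-(1H-pyrrol-2-yl)-1,3-oxazole, is a row of three heteroaromatic rings. The indole is joined through C3 to oxazole C5, and oxazole C2 carries the pyrrol-2-yl group. There is no stereocenter, so the difficulty is regiochemical: bromine at indole C6, methoxy at C4, iodine at oxazole C4, and a C3–C5 ring–ring bond flanked on both sides (C4–OMe and C4–I). The C–I and C–Br bonds will not survive zerovalent palladium or halogen–metal exchange once both are present. The free pyrrole and indole will not survive electrophilic halogen sources, oxidants or strong acid, and an electrophilic iodination at the end would strike the pyrrole before the oxazole. Oxazole C4–H is also the least acidic position of that ring, so a late deprotonation there must compete with other C–H bonds; the iodine is better placed early, by a step whose regiochemistry is fixed by mechanism. The feature that opens the route lies in the indole benzene ring. Seen from C3a it is a 4-bromo-2-methoxyphenyl group whose one ortho carbon (C4) carries methoxy and whose other ortho carbon (the future C7a) carries hydrogen, so a nitrene delivered from a two-carbon unit on C3a can form only N1–C7a. Once oxazole C4 carries iodine, neither atom next to oxazole C5 can accept the nitrene either.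

## Retrosynthesis

**19 ⇐ 18.** The last bond cut is the N–CH2 bond of an SEM group on the pyrrole nitrogen. The pyrrole must be masked because the route uses amide bases, an ylide and azide. SEM is preferred to a carbamate because it does not activate pyrrole C5–H toward LiN(iPr)2 at −78 °C and does not yield to nucleophiles. It is preferred to a bulky N-silyl group because it fits next to the oxazole and is not labile there. The indole nitrogen needs no protection, since the indole is formed one step earlier. The forward step must only spare C–I, C–Br and two NH heterocycles.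

**18 ⇐ 15 (through 16 and 17).** The N1–C7a bond is cut, leading to vinyl azide 15, in which the arene and the iodooxazole sit on the same alkene carbon and the azide on the other.
- Against the neighbouring cut at indole C3–oxazole C5: a cross-coupling there would join two ortho-substituted carbons and would have to tell three carbon–halogen bonds apart.
- Against carrying an oxazole with C4–H through the ring closure: a nitrene closes readily onto five-membered heteroarenes, so oxazole C4–H would be a competing acceptor. With iodine already at C4 this path is closed, and no late iodination is needed.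
- Gain: the precursor has no indole, only a 1,1-diaryl alkene.
- Demand on the forward step: N2 loss and closure at arene C6–H faster than hydrogen migration in the nitrene.

**15 ⇐ 13 ⇐ 11 (through 12).** The C=C bond of 15 is traced to the tertiary β-azido alcohol 13 by dehydration. The C–N3 bond of 13 is traced to epoxide 12 (azide attack at CH2), and the epoxide CH2 to methylene transfer onto diaryl ketone 11. Indole C2 thus arrives as a one-carbon ylide unit and N1 as azide. Ketone 11 places arene and oxazole on one carbon by carbonyl chemistry, which is why no coupling at indole C3 is needed. The epoxide is not isolated because a 2,2-diaryl oxirane with an electron-rich aryl group rearranges on acid or silica.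

**11 ⇐ 10 ⇐ 7 + 8 (through 9).** The ketone comes from carbinol 10. The carbinol C–C bond is cut to aldehyde 8, which is bought with bromine and methoxy in place, and the 4-iodo-5-lithiooxazole 9. Intermediate 9 is the end point of a halogen dance on 5-iodooxazole 7. One operation moves the iodine to C4 and generates the C5 nucleophile, so the iodine position follows from carbanion stability, not from competition between C–H bonds. This replaces a C4 deprotonation on the finished tricycle.

**7 ⇐ 5 ⇐ 3 ⇐ 1 + 2.** Iodide 7 comes from SEM-protected pyrrolyloxazole 5 by lithiation at C5 (through 6) and iodine quench. Oxazole 5 comes from 3 by N-alkylation (through 4). Oxazole 3 is cut through O1–C5 and N3–C4 to amide 1 and bromoacetal 2, so the pyrrole is bought and the amide carbon becomes oxazole C2.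

## Roads not taken

**Alternative 1: Danheiser benzannulation of a pyrrolyl diazoketone.**
- Cut: the whole benzene ring of the indole (C7–C7a, C4–C5, C6–C7, C3a–C4).
- Forward key step: irradiation of diazoketone A1 triggers a Wolff rearrangement to a pyrrol-2-ylketene, which adds siloxyalkyne A2. The cyclobutenone opens and the dienylketene closes onto pyrrole C3 to give the 4-hydroxy-6-siloxyindole A3.
- Merits: four C–C bonds and a ring in one operation; regiochemistry set by the polarity of the alkyne; two differentiated oxygens; no coupling at indole C3.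
- Weak points: C6 must end as C–Br, so the C6 oxygen has to be desilylated, triflated and exchanged for bromine through a boron or tin intermediate, after methylation at C4. A1 is itself a 2,4-disubstituted pyrrole needing several steps. The oxazole of A3 still lacks both the pyrrole and the iodine.
- Comparison: the benzannulation is the more powerful ring construction and would be the better choice for analogues with oxygen at C6. For 19 it builds the arene with the wrong substituent, whereas the chosen plan buys the arene ready-made as 8 and is considerably shorter.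

**Alternative 2: Azavinyl carbene transannulation of a sulfonyl triazole.**
- Cut: through the oxazole (O1–C5 and N3–C2).
- Forward key step: Rh2(OAc)4, the divalent rhodium acetate dimer, opens N-tosyltriazole A4 to an α-imino carbene. This takes up the oxygen of aldehyde A5 and closes through nitrogen; base then expels toluenesulfinate to give oxazole A6.
- Merits: the most convergent of the four plans, since the indole and pyrrole halves meet as the central ring forms; neutral conditions; no organolithium.
- Weak points: A4 must be assembled from a preformed bromomethoxyindole in about five steps, one an alkynylation that must distinguish C3–I from C6–Br. The carbene sits on an electron-rich indol-3-yl carbon, and A5 is a hindered, deactivated aldehyde. Above all, A6 has hydrogen at oxazole C4. The iodine would have to go in last, by deprotonation at the least acidic oxazole position in a molecule with a carbamate-activated pyrrole C5–H and an arene C–H between methoxy and bromine, or by an electrophile that the pyrrole would intercept.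
- Comparison: in convergence, and probably in step count to the iodine-free tricycle, this road is at least as good. The chosen plan sets against it that the iodine enters early at a position fixed by the halogen dance, and then shields oxazole C4 in the ring-forming step.

**Alternative 3: Paal–Knorr pyrrole built last on the iodooxazole.**
- Cut: both N–C bonds of the pyrrole.
- Forward key step: NH4OAc condenses with the aldehyde and the ketone of 1,4-dicarbonyl compound A7 to give pyrrole A8; detosylation would finish.
- Merits: the pyrrole is never protected and never meets bases or oxidants; the iodine is already in place; the condensation is dependable.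
- Weak points: A7 is a 2-acyloxazole with a free aldehyde. Making it means acylating C2 of an iodinated indolyl-oxazole, where C2-metalated oxazoles equilibrate with open-chain isocyanide enolates and the C4–I bond invites exchange. The four-carbon chain must be carried with its aldehyde masked. The indole–oxazole bond and the iodination remain separate problems.
- Comparison: this road saves the two protecting-group steps that the chosen plan spends on the pyrrole, which is a real advantage. It pays with a longer construction of the simplest ring, which the chosen plan buys as amide 1.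

Key step: step 8

**Assumption:** step 7 is expected to give vinyl azide 15 as a mixture of alkene isomers. It is drawn and named as the Z isomer (azide cis to the oxazole); both isomers pass through azirine 16 in step 8.

## Route

Step 1
Reactants: 1 1H-pyrrole-2-carboxamide; 2 bromoacetaldehyde diethyl acetal (2-bromo-1,1-diethoxyethane)
Product: 3 2-(1H-pyrrol-2-yl)-1,3-oxazole
Conditions: 2 (1.5 equiv), neat, 120 °C
Reagents that add atoms: none
Why: Blümlein–Lewy oxazole synthesis from a primary amide and a masked α-halo aldehyde: the amide oxygen displaces bromide, the HBr set free unmasks the aldehyde, nitrogen condenses with it and loss of ethanol aromatizes, so the amide carbon becomes oxazole C2 and C4 and C5 stay unsubstituted; the acyl-type substituent makes the pyrrole reasonably tolerant of the acid released.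

Step 2
Reactants: 3 2-(1H-pyrrol-2-yl)-1,3-oxazole
Product: 5 2-(1-SEM-1H-pyrrol-2-yl)-1,3-oxazole, via sodium pyrrolide 4 (not isolated)
Conditions: NaH, DMF, 0 °C; then SEMCl, 0 °C → rt
Reagents that add atoms: 2-(trimethylsilyl)ethoxymethyl chloride (SEMCl), C[Si](C)(C)CCOCCl
Why: N-alkylation (SN2) of pyrrolide 4 by the reactive α-chloro ether; NaH removes only the N–H, and the oxazole nitrogen is a much poorer nucleophile than the pyrrolide.

Step 3
Reactants: 5 2-(1-SEM-1H-pyrrol-2-yl)-1,3-oxazole
Product: 7 5-iodo-2-(1-SEM-1H-pyrrol-2-yl)-1,3-oxazole, via 5-lithiooxazole 6 (not isolated)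
Conditions: LiN(iPr)2 (1.1 equiv), THF, −78 °C; then transfer into I2 (1.2 equiv), THF, −78 °C
Reagents that add atoms: iodine, II
Why: Deprotonation and iodine quench: H5 next to the ring oxygen is the most acidic C–H of a 2-substituted oxazole and its lithio derivative 6 does not ring-open (only 2-lithiooxazoles do); LiN(iPr)2 at −78 °C leaves the pyrrole C–H next to N-SEM untouched, and inverse addition keeps 6 away from 7 so that no halogen migration starts here.

Step 4
Reactants: 7 5-iodo-2-(1-SEM-1H-pyrrol-2-yl)-1,3-oxazole; 8 4-bromo-2-methoxybenzaldehyde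
Product: 10 (4-bromo-2-methoxyphenyl)[4-iodo-2-(1-SEM-1H-pyrrol-2-yl)-1,3-oxazol-5-yl]methanol (racemic), via 4-iodo-5-lithiooxazole 9 (not isolated)
Conditions: LiN(iPr)2 (1.2 equiv), THF, −78 °C; then 8, −78 → −20 °C
Reagents that add atoms: none
Why: Halogen dance followed by carbonyl addition: LiN(iPr)2 removes H4, the only oxazole C–H of 7 and acidified by the adjacent iodine, and intermolecular iodine–lithium exchange relays the metal to C5, ending at the most stabilized carbanion 9 (next to ring oxygen, ortho to iodine), which adds to aldehyde 8; the stabilized heteroaryllithium does not exchange with the aryl bromide at −78 °C, and the carbinol center forms racemic and is removed in step 5.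

Step 5
Reactants: 10 (4-bromo-2-methoxyphenyl)[4-iodo-2-(1-SEM-1H-pyrrol-2-yl)-1,3-oxazol-5-yl]methanol
Product: 11 (4-bromo-2-methoxyphenyl)[4-iodo-2-(1-SEM-1H-pyrrol-2-yl)-1,3-oxazol-5-yl]methanone
Conditions: Dess–Martin periodinane, CH2Cl2, 0 °C → rt
Reagents that add atoms: none
Why: Dess–Martin oxidation of a doubly benzylic secondary alcohol to the diaryl ketone under nearly neutral conditions; the aryl halides, the SEM group and the deactivated pyrrole are not affected, and the ketone has no enolizable hydrogen.

Step 6
Reactants: 11 (4-bromo-2-methoxyphenyl)[4-iodo-2-(1-SEM-1H-pyrrol-2-yl)-1,3-oxazol-5-yl]methanone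
Product: 13 2-azido-1-(4-bromo-2-methoxyphenyl)-1-[4-iodo-2-(1-SEM-1H-pyrrol-2-yl)-1,3-oxazol-5-yl]ethan-1-ol (racemic), via terminal epoxide 12 (not isolated)
Conditions: Me3S+ I−, NaH, DMSO–THF, 0 °C → rt; then NaN3, H2O, 70 °C
Reagents that add atoms: trimethylsulfonium iodide, C[S+](C)C.[I-]; sodium azide, [Na+].[N-]=[N+]=[N-]
Why: Corey–Chaykovsky epoxidation then azidolysis in one pot: dimethylsulfonium methylide adds 1,2 to the non-enolizable diaryl ketone and closes to epoxide 12, which is kept away from silica and acid, and azide then opens it by SN2 at the unhindered CH2 under basic conditions; azide is added only after the ketone is consumed, because in 11 the C4–I bond is β to the carbonyl and open to addition–elimination; the tertiary carbinol center is racemic and disappears in step 7.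

Step 7
Reactants: 13 2-azido-1-(4-bromo-2-methoxyphenyl)-1-[4-iodo-2-(1-SEM-1H-pyrrol-2-yl)-1,3-oxazol-5-yl]ethan-1-ol
Product: 15 5-[(Z)-2-azido-1-(4-bromo-2-methoxyphenyl)ethenyl]-4-iodo-2-(1-SEM-1H-pyrrol-2-yl)-1,3-oxazole, via Burgess sulfamate ester 14 (not isolated)
Conditions: Burgess reagent (1.5 equiv), THF, rt → 40 °C, dark
Reagents that add atoms: none
Why: Burgess dehydration of a tertiary doubly benzylic alcohol through sulfamate ester 14 (syn elimination with strong ionization character); the only β-hydrogens are on CH2N3, so the vinyl azide is the only alkene that can form, and 40 °C is below the temperature at which a β-aryl vinyl azide loses N2; the alkene geometry is not controlled and need not be.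

Step 8
Reactants: 15 5-[(Z)-2-azido-1-(4-bromo-2-methoxyphenyl)ethenyl]-4-iodo-2-(1-SEM-1H-pyrrol-2-yl)-1,3-oxazole
Product: 18 5-(6-bromo-4-methoxy-1H-indol-3-yl)-4-iodo-2-(1-SEM-1H-pyrrol-2-yl)-1,3-oxazole, via 2H-azirine 16 (not isolated), via 7aH-indole 17 (not isolated)
Conditions: Rh2(O2CC3F7)4 (5 mol %), PhMe (0.02 M), 4 Å MS, 60 → 100 °C, dark
Reagents that add atoms: none
Why: Loss of N2 from 15, thermally or after coordination of the azide to the electrophilic divalent rhodium carboxylate, gives 2H-azirine 16, which reopens at its C2–N bond to the vinylnitrene or its rhodium complex, so both alkene isomers of 15 converge. The nitrene nitrogen, the two alkene carbons and the C1–C6 bond of the arene close by a 1,5-electrocyclization (five atoms, six π electrons) that forms N1–C7a and the pyrrole ring as 7aH-indole 17, and a 1,5-hydrogen shift from C7a to nitrogen gives aromatic 18. The closest known reactions are the Hemetsberger indole synthesis and the thermal or rhodium carboxylate-catalysed conversion of β-aryl vinyl azides and 2-aryl-2H-azirines into indoles. No stereocenter remains, since those of 16 and 17 are transient. The step needs site selectivity among the four atoms next to the two ipso carbons: arene C2 carries OMe, oxazole C4 carries iodine, oxazole O1 cannot accept the nitrene, and only arene C6–H can close and rearomatize; without the iodine, closure onto oxazole C4–H would be a serious competitor, since Hemetsberger closures onto five-membered heteroarenes are facile. It also needs ring closure to outrun 1,2-hydrogen migration in the nitrene, which the catalyst, the electron-rich arene and high dilution are meant to secure. C–Br, C–I and the SEM group are inert to the rhodium carboxylate and to 100 °C in the dark.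

Step 9
Reactants: 18 5-(6-bromo-4-methoxy-1H-indol-3-yl)-4-iodo-2-(1-SEM-1H-pyrrol-2-yl)-1,3-oxazole
Product: 19 5-(6-bromo-4-methoxy-1H-indol-3-yl)-4-iodo-2-(1H-pyrrol-2-yl)-1,3-oxazole
Conditions: Bu4NF (1 M in THF, 5 equiv), THF, 65 °C
Reagents that add atoms: none
Why: Fluoride-induced SEM cleavage: attack at silicon releases fluorotrimethylsilane and ethylene, and the remaining N–CH2–O fragment loses formaldehyde because the 2-(oxazolyl)pyrrolide is a good leaving group; aryl bromide, oxazolyl iodide and the indole N–H tolerate Bu4NF at 65 °C.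

## Compound list

1 | 1H-pyrrole-2-carboxamide | NC(=O)c1ccc[nH]1 | starting material
2 | bromoacetaldehyde diethyl acetal (2-bromo-1,1-diethoxyethane) | CCOC(CBr)OCC | starting material
3 | 2-(1H-pyrrol-2-yl)-1,3-oxazole | c1coc(n1)-c1ccc[nH]1 | intermediate
4 | sodium 2-(1,3-oxazol-2-yl)pyrrol-1-ide | [Na+].c1coc(n1)-c1ccc[n-]1 | intermediate (not isolated)
5 | 2-(1-{[2-(trimethylsilyl)ethoxy]methyl}-1H-pyrrol-2-yl)-1,3-oxazole | C[Si](C)(C)CCOCn1cccc1-c1ncco1 | intermediate
6 | [2-(1-SEM-1H-pyrrol-2-yl)-1,3-oxazol-5-yl]lithium | [Li]c1cnc(-c2cccn2COCC[Si](C)(C)C)o1 | intermediate (not isolated)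
7 | 5-iodo-2-(1-SEM-1H-pyrrol-2-yl)-1,3-oxazole | C[Si](C)(C)CCOCn1cccc1-c1ncc(I)o1 | intermediate
8 | 4-bromo-2-methoxybenzaldehyde | COc1cc(Br)ccc1C=O | starting material
9 | [4-iodo-2-(1-SEM-1H-pyrrol-2-yl)-1,3-oxazol-5-yl]lithium | [Li]c1oc(-c2cccn2COCC[Si](C)(C)C)nc1I | intermediate (not isolated)
10 | (4-bromo-2-methoxyphenyl)[4-iodo-2-(1-SEM-1H-pyrrol-2-yl)-1,3-oxazol-5-yl]methanol (racemic) | COc1cc(Br)ccc1C(O)c1oc(-c2cccn2COCC[Si](C)(C)C)nc1I | intermediate
11 | (4-bromo-2-methoxyphenyl)[4-iodo-2-(1-SEM-1H-pyrrol-2-yl)-1,3-oxazol-5-yl]methanone | COc1cc(Br)ccc1C(=O)c1oc(-c2cccn2COCC[Si](C)(C)C)nc1I | intermediate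
12 | 5-[2-(4-bromo-2-methoxyphenyl)oxiran-2-yl]-4-iodo-2-(1-SEM-1H-pyrrol-2-yl)-1,3-oxazole (racemic) | COc1cc(Br)ccc1C1(CO1)c1oc(-c2cccn2COCC[Si](C)(C)C)nc1I | intermediate (not isolated)
13 | 2-azido-1-(4-bromo-2-methoxyphenyl)-1-[4-iodo-2-(1-SEM-1H-pyrrol-2-yl)-1,3-oxazol-5-yl]ethan-1-ol (racemic) | COc1cc(Br)ccc1C(O)(CN=[N+]=[N-])c1oc(-c2cccn2COCC[Si](C)(C)C)nc1I | intermediate
14 | triethylammonium N-(methoxycarbonyl)sulfamate ester of alcohol 13 (racemic) | CC[NH+](CC)CC.COC(=O)[N-]S(=O)(=O)OC(CN=[N+]=[N-])(c1ccc(Br)cc1OC)c1oc(-c2cccn2COCC[Si](C)(C)C)nc1I | intermediate (not isolated)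
15 | 5-[(Z)-2-azido-1-(4-bromo-2-methoxyphenyl)ethenyl]-4-iodo-2-(1-SEM-1H-pyrrol-2-yl)-1,3-oxazole | [N-]=[N+]=N/C=C(/c1ccc(Br)cc1OC)c1oc(-c2cccn2COCC[Si](C)(C)C)nc1I | intermediate
16 | 5-[2-(4-bromo-2-methoxyphenyl)-2H-azirin-2-yl]-4-iodo-2-(1-SEM-1H-pyrrol-2-yl)-1,3-oxazole (racemic) | COc1cc(Br)ccc1C1(C=N1)c1oc(-c2cccn2COCC[Si](C)(C)C)nc1I | intermediate (not isolated)
17 | 5-(6-bromo-4-methoxy-7aH-indol-3-yl)-4-iodo-2-(1-SEM-1H-pyrrol-2-yl)-1,3-oxazole (racemic) | COC1=CC(Br)=CC2N=CC(c3oc(-c4cccn4COCC[Si](C)(C)C)nc3I)=C12 | intermediate (not isolated)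
18 | 5-(6-bromo-4-methoxy-1H-indol-3-yl)-4-iodo-2-(1-SEM-1H-pyrrol-2-yl)-1,3-oxazole | COc1cc(Br)cc2[nH]cc(-c3oc(-c4cccn4COCC[Si](C)(C)C)nc3I)c12 | intermediate
19 | 5-(6-bromo-4-methoxy-1H-indol-3-yl)-4-iodo-2-(1H-pyrrol-2-yl)-1,3-oxazole | COc1cc(Br)cc2[nH]cc(-c3oc(-c4ccc[nH]4)nc3I)c12 | target

## Step count and risks

Total step count: 9. Longest linear sequence: 9 steps (1 → 3 → 5 → 7 → 10 → 11 → 13 → 15 → 18 → 19); aldehyde 8 enters in step 4.

**Step 8 (key step).**
- What may go wrong: 1,2-hydrogen migration in the vinylnitrene (the azide carbon carries hydrogen) outrunning ring closure, so that material drains into an open-chain isomer; ipso attack at the iodine-bearing oxazole carbon with loss of iodine; slowing of the catalyst by coordination of the oxazole nitrogen.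
- Fallback (sets out from 7, returns at 18): the nitrene closure is given up for a cross-coupling of a purchased indole. Iodide 7 is treated with LiN(iPr)2 and then I2 to give 4,5-diiodo-2-(1-SEM-1H-pyrrol-2-yl)-1,3-oxazole F1. Purchased 6-bromo-4-methoxy-1H-indole F2 is N-silylated (NaH, iPr3SiCl) to 6-bromo-4-methoxy-1-(triisopropylsilyl)-1H-indole F3 and iodinated with N-iodosuccinimide to 6-bromo-3-iodo-4-methoxy-1-(triisopropylsilyl)-1H-indole F4. Iodine–magnesium exchange (iPrMgCl·LiCl, −40 °C) and trapping with 2-isopropoxy-4,4,5,5-tetramethyl-1,3,2-dioxaborolane give 6-bromo-4-methoxy-3-(4,4,5,5-tetramethyl-1,3,2-dioxaborolan-2-yl)-1-(triisopropylsilyl)-1H-indole F5. Suzuki–Miyaura coupling of F5 with F1 (PdCl2(dppf), K3PO4, dioxane–H2O, 60 °C) at the more reactive C5–I bond gives 5-[6-bromo-4-methoxy-1-(triisopropylsilyl)-1H-indol-3-yl]-4-iodo-2-(1-SEM-1H-pyrrol-2-yl)-1,3-oxazole F6. Bu4NF at 0 °C removes the N-silyl group to give 18.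

**Step 4.**
- What may go wrong: incomplete iodine migration, or disproportionation into iodine-free and doubly iodinated oxazole anions, so that the aldehyde is captured by a carbanion without iodine at C4; competing deprotonation next to N-SEM.
- Fallback (sets out from 5, returns at 11): the iodine is introduced after the carbonyl group. Oxazole 5 is lithiated as in step 3 (6) and added to 8 to give (4-bromo-2-methoxyphenyl)[2-(1-SEM-1H-pyrrol-2-yl)-1,3-oxazol-5-yl]methanol F7. Dess–Martin oxidation gives (4-bromo-2-methoxyphenyl)[2-(1-SEM-1H-pyrrol-2-yl)-1,3-oxazol-5-yl]methanone F8. Directed magnesiation of F8 at oxazole C4 with TMPMgCl·LiCl (TMP = 2,2,6,6-tetramethylpiperidide; −40 °C; the site is ortho to the carbonyl and the ketone is not enolizable), then I2, gives 11.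

**Step 6.**
- What may go wrong: slow ylide addition to a ketone flanked by OMe and I; acid-induced rearrangement of the 2,2-diaryl epoxide; azide attack at the tertiary carbon instead of CH2.
- Fallback (sets out from 7, returns at 13): the azide is brought in on the electrophile. Purchased 2-bromo-1-(4-bromo-2-methoxyphenyl)ethan-1-one F9 and NaN3 (acetone–H2O, rt) give 2-azido-1-(4-bromo-2-methoxyphenyl)ethan-1-one F10. Carbanion 9, made from 7 as in step 4, is transmetalated with LaCl3·2LiCl to suppress enolization and added to F10 at −78 °C to give 13 directly, bypassing 10, 11 and 12.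

**Step 1.**
- What may go wrong: acid-induced oligomerization of the pyrrole under the HBr released at 120 °C; incomplete cyclodehydration.
- Fallback (sets out from 1, returns at 3): a more reactive α-bromo ketone under buffered conditions, then removal of the extra carboxyl group. Amide 1 and ethyl bromopyruvate (NaHCO3, THF, 60 °C; then (CF3CO)2O, pyridine) give ethyl 2-(1H-pyrrol-2-yl)-1,3-oxazole-4-carboxylate F11. LiOH gives 2-(1H-pyrrol-2-yl)-1,3-oxazole-4-carboxylic acid F12. Protodecarboxylation (Cu2O, quinoline, 180 °C) gives 3.

## Further compounds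

F1 | step 8 | 4,5-diiodo-2-(1-{[2-(trimethylsilyl)ethoxy]methyl}-1H-pyrrol-2-yl)-1,3-oxazole | C[Si](C)(C)CCOCn1cccc1-c1nc(I)c(I)o1
F2 | step 8 | 6-bromo-4-methoxy-1H-indole | COc1cc(Br)cc2[nH]ccc12
F3 | step 8 | 6-bromo-4-methoxy-1-(triisopropylsilyl)-1H-indole | COc1cc(Br)cc2c1ccn2[Si](C(C)C)(C(C)C)C(C)C
F4 | step 8 | 6-bromo-3-iodo-4-methoxy-1-(triisopropylsilyl)-1H-indole | COc1cc(Br)cc2c1c(I)cn2[Si](C(C)C)(C(C)C)C(C)C
F5 | step 8 | 6-bromo-4-methoxy-3-(4,4,5,5-tetramethyl-1,3,2-dioxaborolan-2-yl)-1-(triisopropylsilyl)-1H-indole | COc1cc(Br)cc2c1c(B1OC(C)(C)C(C)(C)O1)cn2[Si](C(C)C)(C(C)C)C(C)C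
F6 | step 8 | 5-[6-bromo-4-methoxy-1-(triisopropylsilyl)-1H-indol-3-yl]-4-iodo-2-(1-{[2-(trimethylsilyl)ethoxy]methyl}-1H-pyrrol-2-yl)-1,3-oxazole | COc1cc(Br)cc2c1c(-c1oc(-c3cccn3COCC[Si](C)(C)C)nc1I)cn2[Si](C(C)C)(C(C)C)C(C)C
F7 | step 4 | (4-bromo-2-methoxyphenyl)[2-(1-{[2-(trimethylsilyl)ethoxy]methyl}-1H-pyrrol-2-yl)-1,3-oxazol-5-yl]methanol (racemic) | COc1cc(Br)ccc1C(O)c1cnc(-c2cccn2COCC[Si](C)(C)C)o1
F8 | step 4 | (4-bromo-2-methoxyphenyl)[2-(1-{[2-(trimethylsilyl)ethoxy]methyl}-1H-pyrrol-2-yl)-1,3-oxazol-5-yl]methanone | COc1cc(Br)ccc1C(=O)c1cnc(-c2cccn2COCC[Si](C)(C)C)o1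
F9 | step 6 | 2-bromo-1-(4-bromo-2-methoxyphenyl)ethan-1-one | COc1cc(Br)ccc1C(=O)CBr
F10 | step 6 | 2-azido-1-(4-bromo-2-methoxyphenyl)ethan-1-one | COc1cc(Br)ccc1C(=O)CN=[N+]=[N-]
F11 | step 1 | ethyl 2-(1H-pyrrol-2-yl)-1,3-oxazole-4-carboxylate | CCOC(=O)c1coc(n1)-c1ccc[nH]1
F12 | step 1 | 2-(1H-pyrrol-2-yl)-1,3-oxazole-4-carboxylic acid | OC(=O)c1coc(n1)-c1ccc[nH]1
A1 | alternative 1 | 2-diazo-1-[4-(1,3-oxazol-5-yl)-1-{[2-(trimethylsilyl)ethoxy]methyl}-1H-pyrrol-2-yl]ethan-1-one | [N-]=[N+]=CC(=O)c1cc(-c2cnco2)cn1COCC[Si](C)(C)C
A2 | alternative 1 | (ethynyloxy)triisopropylsilane | C#CO[Si](C(C)C)(C(C)C)C(C)C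
A3 | alternative 1 | 3-(1,3-oxazol-5-yl)-6-[(triisopropylsilyl)oxy]-1-{[2-(trimethylsilyl)ethoxy]methyl}-1H-indol-4-ol | Oc1cc(O[Si](C(C)C)(C(C)C)C(C)C)cc2n(COCC[Si](C)(C)C)cc(-c3cnco3)c12
A4 | alternative 2 | 4-(6-bromo-4-methoxy-1-tosyl-1H-indol-3-yl)-1-tosyl-1H-1,2,3-triazole | COc1cc(Br)cc2n(S(=O)(=O)c3ccc(C)cc3)cc(-c3cn(S(=O)(=O)c4ccc(C)cc4)nn3)c12
A5 | alternative 2 | tert-butyl 2-formyl-1H-pyrrole-1-carboxylate | CC(C)(C)OC(=O)n1cccc1C=O
A6 | alternative 2 | tert-butyl 2-[5-(6-bromo-4-methoxy-1-tosyl-1H-indol-3-yl)-1,3-oxazol-2-yl]-1H-pyrrole-1-carboxylate | COc1cc(Br)cc2n(S(=O)(=O)c3ccc(C)cc3)cc(-c3cnc(-c4cccn4C(=O)OC(C)(C)C)o3)c12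
A7 | alternative 3 | 4-[5-(6-bromo-4-methoxy-1-tosyl-1H-indol-3-yl)-4-iodo-1,3-oxazol-2-yl]-4-oxobutanal | COc1cc(Br)cc2n(S(=O)(=O)c3ccc(C)cc3)cc(-c3oc(C(=O)CCC=O)nc3I)c12
A8 | alternative 3 | 5-(6-bromo-4-methoxy-1-tosyl-1H-indol-3-yl)-4-iodo-2-(1H-pyrrol-2-yl)-1,3-oxazole | COc1cc(Br)cc2n(S(=O)(=O)c3ccc(C)cc3)cc(-c3oc(-c4ccc[nH]4)nc3I)c12
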